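**Plan**

- Numbering: ring A carries the butanoyl group on C1, oxygen on C2, C4 and C6, the gem-dimethyl group on C3 and the CH2 bridge on C5; ring B is the resorcinol ring.
- Retrosynthesis: the two butanoyl C–C bonds are cut first (ring B, then C1 of ring A). Ring A is then opened at C1–C2, C5–C6 and C2–C3 to a 4,4-dimethylcyclobutenone and ethoxyacetylene. The cyclobutenone is cut into dimethylketene and a benzylic ynol ether, and that at the propargylic C–C bond and the aryl–CH2 bond.
- Forward order: ring B is bought as 2,5-dimethylresorcinol and receives its bridge carbon by formylation; the four-membered ring follows by ketene–alkyne cycloaddition; ring A arises in step 7; then both butanoyl groups are attached and the phenols are set free.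
- Enabling feature: C3 is quaternary and sits between the oxygenated carbons C2 and C4, so ring A is a 6,6-dimethylcyclohexa-2,4-dienone that cannot aromatise, with oxygen on alternate ring carbons. This is the direct output of a vinylketene from a 3-alkoxy-4,4-dimethylcyclobutenone and an alkoxyalkyne.
- Stereochemistry: the target has no stereocentre and no stereogenic double bond; the one transient quaternary centre of the alkenylcyclobutenone intermediate is racemic and is erased in the same step.

Key step: step 7

Assumption: ring A of the target is an enolised β-triketone, the given SMILES shows one of its rapidly interconverting tautomers, and all ring A compounds after the hydrolysis step are drawn in the matching tautomer.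

**Route**

Step 1
Reactants: 1 2,5-dimethylresorcinol
Product: 2 1,3-dimethoxy-2,5-dimethylbenzene
Conditions: MeI, K2CO3, acetone, reflux
Reagents that add atoms: iodomethane, CI
Why: Williamson O-methylation of both phenols with a mild carbonate base masks them for the organolithium, ketene and Lewis acid steps that follow.

Step 2
Reactants: 2 1,3-dimethoxy-2,5-dimethylbenzene
Product: 4 2,4-dimethoxy-3,6-dimethylbenzaldehyde, via aryl iminium salt 3 (not isolated)
Conditions: POCl3, DMF, 0 °C to 80 °C; then H2O, 50 °C
Reagents that add atoms: N,N-dimethylformamide, CN(C)C=O; water, O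
Why: Vilsmeier–Haack formylation attacks one of the two equivalent free ring positions, each ortho and para to a methoxy group, and the formyl group then deactivates the ring against a second substitution, so the bridge carbon is attached once and cleanly.

Step 3
Reactants: 4 2,4-dimethoxy-3,6-dimethylbenzaldehyde
Product: 5 (2,4-dimethoxy-3,6-dimethylphenyl)methanol
Conditions: NaBH4, MeOH, 0 °C
Reagents that add atoms: none
Why: NaBH4 reduces the aryl aldehyde chemoselectively to the benzylic alcohol without touching the ethers.

Step 4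
Reactants: 5 (2,4-dimethoxy-3,6-dimethylphenyl)methanol
Product: 6 2,4-dimethoxy-3,6-dimethylbenzyl bromide
Conditions: PBr3, Et2O, 0 °C; crude bromide used at once
Reagents that add atoms: phosphorus tribromide, BrP(Br)Br
Why: Standard conversion of a benzylic alcohol into the bromide with PBr3 at low temperature, the flanking methoxy and methyl groups retarding self-alkylation of this electron-rich halide, which is nevertheless used without storage.

Step 5
Reactants: 6 2,4-dimethoxy-3,6-dimethylbenzyl bromide; 7 ethoxyacetylene
Product: 9 1-(3-ethoxyprop-2-yn-1-yl)-2,4-dimethoxy-3,6-dimethylbenzene, via lithium ethoxyacetylide 8 (not isolated)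
Conditions: 7, n-BuLi, THF, −78 °C; then 6, DMPU, −78 °C to 0 °C
Reagents that add atoms: none
Why: SN2 alkylation of a lithium alkoxyacetylide by a reactive benzylic bromide in THF with a dipolar cosolvent is the standard route to 1-alkoxy-1-alkynes, and the low temperature and the absence of excess base keep the benzylic propargylic position from isomerising to the allene.

Step 6
Reactants: 9 1-(3-ethoxyprop-2-yn-1-yl)-2,4-dimethoxy-3,6-dimethylbenzene; 10 isobutyryl chloride
Product: 12 2-(2,4-dimethoxy-3,6-dimethylbenzyl)-3-ethoxy-4,4-dimethylcyclobut-2-en-1-one, via dimethylketene 11 (not isolated)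
Conditions: Et3N, CH2Cl2, slow addition of 10, 0 °C to 40 °C
Reagents that add atoms: none
Why: Dimethylketene, released by dehydrochlorination of the acid chloride, undergoes the known ketene–ynol ether [2+2] cycloaddition in which its carbonyl carbon bonds to the nucleophilic benzyl-bearing alkyne carbon and its CMe2 carbon to the ethoxy-bearing carbon, which fixes the 2-benzyl-3-ethoxy-4,4-dimethyl pattern.

Step 7
Reactants: 12 2-(2,4-dimethoxy-3,6-dimethylbenzyl)-3-ethoxy-4,4-dimethylcyclobut-2-en-1-one; 7 ethoxyacetylene
Product: 16 4-(2,4-dimethoxy-3,6-dimethylbenzyl)-3,5-diethoxy-6,6-dimethylcyclohexa-2,4-dien-1-one, via vinylketene 13 (not isolated), via alkenylcyclobutenone 14 (not isolated), via dienylketene 15 (not isolated)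
Conditions: 7 (5 equiv, added in portions), PhMe, sealed tube, 90 °C
Reagents that add atoms: none
Why: Heating opens 12 by conrotatory 4π electrocyclic cleavage of its C(=O)–CMe2 bond to vinylketene 13, whose ketene carbon is the future C2 and whose CMe2 terminus is the future C3. Ketene–alkyne [2+2] cycloaddition with 7 then forms C2–C1 (ketene carbon to the unsubstituted alkyne carbon) and C5–C6 (benzyl-bearing carbon to the ethoxy-bearing carbon), giving 14, which opens reversibly by a second 4π cleavage to dienylketene 15. Ring A, the only ring closed, arises by thermal disrotatory 6π electrocyclisation of 15, which re-forms C2–C3. The closest known reaction type is the Danheiser benzannulation of cyclobutenones with alkoxyalkynes, together with the known addition of ynamines to vinylketenes with a CMe2 terminus, which likewise stops at the 6,6-dimethylcyclohexa-2,4-dienone because C3 bears no hydrogen. No stereocentre is created (the quaternary centre of 14 is racemic and lost on ring opening), and only the isomer of 15 with ketenyl and alkenyl groups cis can close, the reversible opening of 14 feeding it. The step needs the polarity-controlled regiochemistry of the [2+2] (electrophilic ketene carbon to the nucleophilic β-carbon of the ynol ether), secured by the ethoxy group of 7, and trapping of 13 faster than its 1,5-hydrogen shift, secured by the excess of 7 and the moderate temperature.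

Step 8
Reactants: 16 4-(2,4-dimethoxy-3,6-dimethylbenzyl)-3,5-diethoxy-6,6-dimethylcyclohexa-2,4-dien-1-one
Product: 17 2-(2,4-dimethoxy-3,6-dimethylbenzyl)-3,5-dihydroxy-4,4-dimethylcyclohexa-2,5-dien-1-one
Conditions: 2 M HCl, THF, rt
Reagents that add atoms: water, O
Why: Both ethoxy groups are vinylogous ester enol ethers and are hydrolysed by dilute aqueous acid through C-protonation and addition of water, conditions that leave the aryl methyl ethers and the bridge untouched.

Step 9
Reactants: 17 2-(2,4-dimethoxy-3,6-dimethylbenzyl)-3,5-dihydroxy-4,4-dimethylcyclohexa-2,5-dien-1-one; 18 butyryl chloride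
Product: 20 6-butanoyl-2-(2,4-dimethoxy-3,6-dimethylbenzyl)-3,5-dihydroxy-4,4-dimethylcyclohexa-2,5-dien-1-one, via enol butyrate 19 (not isolated)
Conditions: 18 (1.1 equiv), Et3N, CH2Cl2, 0 °C; then DMAP (0.2 equiv), rt
Reagents that add atoms: none
Why: O-Acylation of the enolised trione followed by DMAP-catalysed O-to-C acyl migration is the standard route to 2-acylcyclohexane-1,3-diones and delivers the butanoyl group to C1, the only unsubstituted carbon between two carbonyls, because acyl transfer is reversible and the chelated triketone is the thermodynamic sink for any regioisomeric enol ester.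

Step 10
Reactants: 20 6-butanoyl-2-(2,4-dimethoxy-3,6-dimethylbenzyl)-3,5-dihydroxy-4,4-dimethylcyclohexa-2,5-dien-1-one; 18 butyryl chloride
Product: 21 6-butanoyl-2-(5-butanoyl-2,4-dimethoxy-3,6-dimethylbenzyl)-3,5-dihydroxy-4,4-dimethylcyclohexa-2,5-dien-1-one
Conditions: 18, AlCl3, CH2Cl2, 0 °C to rt; then ice-cold 1 M HCl
Reagents that add atoms: none
Why: Friedel–Crafts acylation takes place at the single free position of ring B, ortho and para to the two methoxy groups, while ring A is protected as its electron-poor aluminium chelate, and any methyl ether cleaved next to the new ketone by the Lewis acid converges with the product in step 11.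

Step 11
Reactants: 21 6-butanoyl-2-(5-butanoyl-2,4-dimethoxy-3,6-dimethylbenzyl)-3,5-dihydroxy-4,4-dimethylcyclohexa-2,5-dien-1-one
Product: 22 6-butanoyl-2-(5-butanoyl-2,4-dihydroxy-3,6-dimethylbenzyl)-3,5-dihydroxy-4,4-dimethylcyclohexa-2,5-dien-1-one
Conditions: BBr3, CH2Cl2, −78 °C to rt; then H2O
Reagents that add atoms: none
Why: BBr3 cleaves aryl methyl ethers by bromide attack on the O-methyl group of the boron-coordinated ether, and the two ketones and the enolised triketone merely form boron chelates that are released on aqueous work-up.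

**Compound list**

1 | 2,5-dimethylresorcinol | Cc1cc(O)c(C)c(O)c1 | starting material
2 | 1,3-dimethoxy-2,5-dimethylbenzene | COc1cc(C)cc(OC)c1C | intermediate
3 | N-(2,4-dimethoxy-3,6-dimethylbenzylidene)-N-methylmethanaminium dichlorophosphate (aryl iminium salt, formed in the flask) | C[N+](C)=Cc1c(C)cc(OC)c(C)c1OC.[O-]P(=O)(Cl)Cl | intermediate
4 | 2,4-dimethoxy-3,6-dimethylbenzaldehyde | O=Cc1c(C)cc(OC)c(C)c1OC | intermediate
5 | (2,4-dimethoxy-3,6-dimethylphenyl)methanol | OCc1c(C)cc(OC)c(C)c1OC | intermediate
6 | 2,4-dimethoxy-3,6-dimethylbenzyl bromide | BrCc1c(C)cc(OC)c(C)c1OC | intermediate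
7 | ethoxyacetylene | C#COCC | starting material
8 | lithium ethoxyacetylide (formed in the flask) | [Li]C#COCC | intermediate
9 | 1-(3-ethoxyprop-2-yn-1-yl)-2,4-dimethoxy-3,6-dimethylbenzene | CCOC#CCc1c(C)cc(OC)c(C)c1OC | intermediate
10 | isobutyryl chloride | CC(C)C(=O)Cl | starting material
11 | dimethylketene (formed in the flask) | CC(C)=C=O | intermediate
12 | 2-(2,4-dimethoxy-3,6-dimethylbenzyl)-3-ethoxy-4,4-dimethylcyclobut-2-en-1-one | O=C1C(Cc2c(C)cc(OC)c(C)c2OC)=C(OCC)C1(C)C | intermediate
13 | 2-(2,4-dimethoxy-3,6-dimethylbenzyl)-3-ethoxy-4-methylpenta-1,3-dien-1-one (vinylketene, formed in the flask) | O=C=C(Cc1c(C)cc(OC)c(C)c1OC)C(OCC)=C(C)C | intermediate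
14 | racemic 4-(2,4-dimethoxy-3,6-dimethylbenzyl)-3-ethoxy-4-(1-ethoxy-2-methylprop-1-en-1-yl)cyclobut-2-en-1-one (formed in the flask) | O=C1C=C(OCC)C1(Cc1c(C)cc(OC)c(C)c1OC)C(OCC)=C(C)C | intermediate
15 | (3E)-4-(2,4-dimethoxy-3,6-dimethylbenzyl)-3,5-diethoxy-6-methylhepta-1,3,5-trien-1-one (dienylketene with ketenyl and alkenyl groups cis, formed in the flask) | O=C=C\C(OCC)=C(/C(OCC)=C(C)C)Cc1c(C)cc(OC)c(C)c1OC | intermediate
16 | 4-(2,4-dimethoxy-3,6-dimethylbenzyl)-3,5-diethoxy-6,6-dimethylcyclohexa-2,4-dien-1-one | O=C1C=C(OCC)C(Cc2c(C)cc(OC)c(C)c2OC)=C(OCC)C1(C)C | intermediate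
17 | 2-(2,4-dimethoxy-3,6-dimethylbenzyl)-3,5-dihydroxy-4,4-dimethylcyclohexa-2,5-dien-1-one | O=C1C=C(O)C(C)(C)C(O)=C1Cc1c(C)cc(OC)c(C)c1OC | intermediate
18 | butyryl chloride | CCCC(=O)Cl | starting material
19 | 4-(2,4-dimethoxy-3,6-dimethylbenzyl)-5-hydroxy-6,6-dimethyl-3-oxocyclohexa-1,4-dien-1-yl butanoate (enol butyrate, formed in the flask) | O=C1C=C(OC(=O)CCC)C(C)(C)C(O)=C1Cc1c(C)cc(OC)c(C)c1OC | intermediate
20 | 6-butanoyl-2-(2,4-dimethoxy-3,6-dimethylbenzyl)-3,5-dihydroxy-4,4-dimethylcyclohexa-2,5-dien-1-one | CCCC(=O)C1=C(O)C(C)(C)C(O)=C(Cc2c(C)cc(OC)c(C)c2OC)C1=O | intermediate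
21 | 6-butanoyl-2-(5-butanoyl-2,4-dimethoxy-3,6-dimethylbenzyl)-3,5-dihydroxy-4,4-dimethylcyclohexa-2,5-dien-1-one | CCCC(=O)C1=C(O)C(C)(C)C(O)=C(Cc2c(C)c(C(=O)CCC)c(OC)c(C)c2OC)C1=O | intermediate
22 | 6-butanoyl-2-(5-butanoyl-2,4-dihydroxy-3,6-dimethylbenzyl)-3,5-dihydroxy-4,4-dimethylcyclohexa-2,5-dien-1-one (CNP0295128.0) | CCCC(=O)C1=C(O)C(C)(C)C(O)=C(Cc2c(C)c(C(=O)CCC)c(O)c(C)c2O)C1=O | target

**Count and risks**

Total step count: 11. Longest linear sequence: 11 steps (1 to 22); 7, 10 and 18 are bought.

The three steps most likely to fail: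

1. Step 7. The ring opening of 12 may need a temperature at which ethoxyacetylene fragments to ketene and ethylene, or vinylketene 13 may isomerise by 1,5-hydrogen shift from a methyl group faster than it is trapped. The fallback takes ring A from the aromatic pool and sets out from 18 and 6. Phloroglucinol F1 would be C-butanoylated with 18 (AlCl3, PhNO2/CH2Cl2) to 1-(2,4,6-trihydroxyphenyl)butan-1-one F2. Geminal C-methylation (MeI, NaOMe, MeOH) should then give butyrylfilicinic acid F3 (2-butanoyl-3,5-dihydroxy-4,4-dimethylcyclohexa-2,5-dien-1-one). C-Benzylation of F3 at its one free ring carbon with bromide 6 (NaOMe, MeOH, 0 °C) comes back to the route at 20.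

2. Step 5. The electron-rich bromide may self-alkylate before it meets the acetylide, or the product may isomerise to the allene under the basic conditions. The fallback attaches the benzyl group after the four-membered ring is made and sets out from 7 and 10 (with 6 as coupling partner). Cycloaddition of dimethylketene 11 with 7 (Et3N, CH2Cl2) should give 3-ethoxy-4,4-dimethylcyclobut-2-en-1-one F4. Bromination at C2 (N-bromosuccinimide, CH2Cl2, 0 °C) would give 2-bromo-3-ethoxy-4,4-dimethylcyclobut-2-en-1-one F5. Bromide 6 would be converted into (2,4-dimethoxy-3,6-dimethylbenzyl)zinc bromide F6 (Zn dust, LiCl, THF). Negishi coupling of F5 with F6 (Pd(PPh3)4, a zerovalent palladium catalyst, THF, rt) comes back to the route at 12.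

3. Step 10. The Lewis acid may cleave or scramble the methylene bridge (loss of the electron-rich benzyl group from the triketone carbon), or ring A may be acylated on oxygen instead of ring B on carbon. The fallback reverses the last two operations and sets out from 20. BBr3 (CH2Cl2, −78 °C to rt) would first give 6-butanoyl-2-(2,4-dihydroxy-3,6-dimethylbenzyl)-3,5-dihydroxy-4,4-dimethylcyclohexa-2,5-dien-1-one F7. Its free resorcinol ring would then be acylated under Hoesch conditions (butyronitrile, ZnCl2, HCl gas, Et2O, 0 °C) to the ketiminium chloride F8. Hydrolysis of F8 in warm water comes back to the route at 22, without passing through 21.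

**Further compounds**

F1 | step 7 | phloroglucinol (benzene-1,3,5-triol) | Oc1cc(O)cc(O)c1
F2 | step 7 | 1-(2,4,6-trihydroxyphenyl)butan-1-one | CCCC(=O)c1c(O)cc(O)cc1O
F3 | step 7 | butyrylfilicinic acid (2-butanoyl-3,5-dihydroxy-4,4-dimethylcyclohexa-2,5-dien-1-one) | CCCC(=O)C1=C(O)C(C)(C)C(O)=CC1=O
F4 | step 5 | 3-ethoxy-4,4-dimethylcyclobut-2-en-1-one | CCOC1=CC(=O)C1(C)C
F5 | step 5 | 2-bromo-3-ethoxy-4,4-dimethylcyclobut-2-en-1-one | CCOC1=C(Br)C(=O)C1(C)C
F6 | step 5 | (2,4-dimethoxy-3,6-dimethylbenzyl)zinc bromide | Br[Zn]Cc1c(C)cc(OC)c(C)c1OC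
F7 | step 10 | 6-butanoyl-2-(2,4-dihydroxy-3,6-dimethylbenzyl)-3,5-dihydroxy-4,4-dimethylcyclohexa-2,5-dien-1-one | CCCC(=O)C1=C(O)C(C)(C)C(O)=C(Cc2c(C)cc(O)c(C)c2O)C1=O
F8 | step 10 | 1-[3-[(3-butanoyl-2,4-dihydroxy-5,5-dimethyl-6-oxocyclohexa-1,3-dien-1-yl)methyl]-4,6-dihydroxy-2,5-dimethylphenyl]butan-1-iminium chloride | CCCC(=O)C1=C(O)C(C)(C)C(O)=C(Cc2c(C)c(C(=[NH2+])CCC)c(O)c(C)c2O)C1=O.[Cl-]
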